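**Retrosynthetic overview**

1. The target is an upper 2,3-cis-3,4-trans 4-arylflavan-3-ol bonded through C4 to C6 of a lower 2,3-trans-3,4-trans flavan-3,4-diol. The lower C4 carbinol is made last, by NaBH4 reduction of the dihydroflavonol ketone 24, after global hydrogenolysis of 23.
2. Key disconnection: C4–C4a of upper ring C. Upper C4 is a diarylmethine trans to the C3 hydroxyl, and C4a of ring A is ortho to O1 and para to the C7 oxygen. Ring C can therefore be closed by attack of C4a on the benzylic carbon of a trans C3–C4 epoxide carried on an aryl ether (22 → 23).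
3. Epoxide 22 comes from E-alkene 21 by reagent-controlled epoxidation. Alkene 21 comes from cross-metathesis of the (S)-allylic aryl ether 10 with the 6-vinyl dihydroflavonol carbonate 20. C2 of 10 is set by iridium-catalysed allylic etherification of carbonate 8 with phenol 4.
4. Lower unit 20 comes from gallacetophenone: iodination, chalcone formation, poly-L-leucine epoxidation, acid-mediated closure of lower ring C, Stille vinylation.
5. Ring order: lower ring C (step 12), then upper ring C (step 17). Rings A and B of both units come from the aromatic starting materials.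

Key step: step 17

Assumption: the (Sa,Sc,Sc)-phosphoramidite is taken to give the (S)-ether in step 6, and the L-fructose-derived ketone the epoxide face drawn in step 16 (the mirror image of the face the D-fructose-derived ketone attacks in trans-stilbene); if either sense is reversed, the antipodal ligand or ketone is used.

**Route**

Step 1
Reactants: 1 2,3-dihydroxybenzaldehyde
Product: 2 2,3-bis(benzyloxy)benzaldehyde
Conditions: BnBr (2.3 equiv), K2CO3, DMF, 60 °C
Reagents that add atoms: benzyl bromide, BrCc1ccccc1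
Why: Williamson ether synthesis on both phenoxides, the aldehyde being inert to carbonate base.

Step 2
Reactants: 2 2,3-bis(benzyloxy)benzaldehyde
Product: 4 2,3-bis(benzyloxy)phenol, via aryl formate 3 (not isolated)
Conditions: mCPBA, CH2Cl2, rt; then K2CO3 (cat.), MeOH, rt
Reagents that add atoms: 3-chloroperoxybenzoic acid, OOC(=O)c1cccc(Cl)c1
Why: Baeyer–Villiger (Dakin-type) oxidation in which the electron-rich aryl group migrates to oxygen, followed by methanolysis of the aryl formate.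

Step 3
Reactants: 5 4-(benzyloxy)benzaldehyde
Product: 6 ethyl (2E)-3-[4-(benzyloxy)phenyl]prop-2-enoate
Conditions: (EtO)2P(O)CH2CO2Et, NaH, THF, 0 °C → rt
Reagents that add atoms: triethyl phosphonoacetate, CCOC(=O)CP(=O)(OCC)OCC
Why: Horner–Wadsworth–Emmons olefination with a stabilised phosphonate, which should give the E-enoate.

Step 4
Reactants: 6 ethyl (2E)-3-[4-(benzyloxy)phenyl]prop-2-enoate
Product: 7 (2E)-3-[4-(benzyloxy)phenyl]prop-2-en-1-ol
Conditions: i-Bu2AlH (2.2 equiv), CH2Cl2, −78 °C; aq. KNaC4H4O6 work-up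
Reagents that add atoms: none
Why: 1,2-reduction of the conjugated ester by the aluminium hydride leaves the alkene and its E geometry intact.

Step 5
Reactants: 7 (2E)-3-[4-(benzyloxy)phenyl]prop-2-en-1-ol
Product: 8 (2E)-3-[4-(benzyloxy)phenyl]prop-2-en-1-yl methyl carbonate
Conditions: ClCO2Me, pyridine, CH2Cl2, 0 °C
Reagents that add atoms: methyl chloroformate, COC(=O)Cl
Why: O-acylation of the primary allylic alcohol gives the linear carbonate needed as the allyl donor.

Step 6
Reactants: 4 2,3-bis(benzyloxy)phenol; 8 (2E)-3-[4-(benzyloxy)phenyl]prop-2-en-1-yl methyl carbonate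
Product: 10 1,2-bis(benzyloxy)-3-{[(1S)-1-[4-(benzyloxy)phenyl]prop-2-en-1-yl]oxy}benzene, via lithium aryloxide 9 (not isolated)
Conditions: 4, n-BuLi, THF, 0 °C; then 8, [Ir(cod)Cl]2 (2 mol %), (Sa,Sc,Sc)-O,O′-(1,1′-binaphthalene-2,2′-diyl) N,N-bis(1-phenylethyl)phosphoramidite (4 mol %), THF, 50 °C, stopped at full conversion
Reagents that add atoms: none
Why: Iridium-catalysed asymmetric allylic etherification, in which the aryloxide attacks the aryl-bearing terminus of the cyclometalated iridium–phosphoramidite allyl complex to give the branched ether, the ligand fixing the face so that the future upper C2 is set as S.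

Step 7
Reactants: 11 gallacetophenone
Product: 12 1-[3,4-bis(benzyloxy)-2-hydroxyphenyl]ethanone
Conditions: BnBr (2.1 equiv), K2CO3, acetone, reflux
Reagents that add atoms: benzyl bromide, BrCc1ccccc1
Why: Williamson ether synthesis selective for the 3- and 4-hydroxyls, because the 2-hydroxyl is held in a hydrogen bond to the ketone.

Step 8
Reactants: 12 1-[3,4-bis(benzyloxy)-2-hydroxyphenyl]ethanone
Product: 13 1-[3,4-bis(benzyloxy)-2-hydroxy-5-iodophenyl]ethanone
Conditions: N-iodosuccinimide, CF3CO2H (cat.), MeCN, rt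
Reagents that add atoms: N-iodosuccinimide, O=C1CCC(=O)N1I
Why: Electrophilic aromatic iodination at C5, which is para to the free phenol and ortho to a benzyloxy group, whereas the other open position is ortho to the acetyl group.

Step 9
Reactants: 13 1-[3,4-bis(benzyloxy)-2-hydroxy-5-iodophenyl]ethanone
Product: 14 1-[3,4-bis(benzyloxy)-5-iodo-2-(methoxymethoxy)phenyl]ethanone
Conditions: NaH, MOMCl, DMF, 0 °C → rt
Reagents that add atoms: chloromethyl methyl ether, COCCl
Why: O-alkylation of the sodium phenoxide gives the acetal that keeps the phenol from cyclising during the basic steps.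

Step 10
Reactants: 14 1-[3,4-bis(benzyloxy)-5-iodo-2-(methoxymethoxy)phenyl]ethanone; 5 4-(benzyloxy)benzaldehyde
Product: 15 (2E)-1-[3,4-bis(benzyloxy)-5-iodo-2-(methoxymethoxy)phenyl]-3-[4-(benzyloxy)phenyl]prop-2-en-1-one
Conditions: KOH (aq. 50 %), EtOH/THF, rt
Reagents that add atoms: none
Why: Claisen–Schmidt condensation of the methyl ketone enolate with the non-enolisable aldehyde, dehydration giving the E-chalcone.

Step 11
Reactants: 15 (2E)-1-[3,4-bis(benzyloxy)-5-iodo-2-(methoxymethoxy)phenyl]-3-[4-(benzyloxy)phenyl]prop-2-en-1-one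
Product: 16 [3,4-bis(benzyloxy)-5-iodo-2-(methoxymethoxy)phenyl]{(2R,3S)-3-[4-(benzyloxy)phenyl]oxiran-2-yl}methanone
Conditions: poly-L-leucine, urea·H2O2, DBU, THF, rt
Reagents that add atoms: hydrogen peroxide (from urea–hydrogen peroxide), OO
Why: Juliá–Colonna epoxidation, in which hydroperoxide adds to the enone bound to the helical poly-L-leucine and closes to the trans (2R,3S)-epoxide, the polypeptide choosing the enone face and so setting the carbons that become lower C3 and C2.

Step 12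
Reactants: 16 [3,4-bis(benzyloxy)-5-iodo-2-(methoxymethoxy)phenyl]{(2R,3S)-3-[4-(benzyloxy)phenyl]oxiran-2-yl}methanone
Product: 18 (2R,3R)-7,8-bis(benzyloxy)-2-[4-(benzyloxy)phenyl]-3-hydroxy-6-iodo-2,3-dihydro-4H-chromen-4-one, via free-phenol epoxide 17 (not isolated)
Conditions: HCl, MeOH/THF, 50 °C; chromatographic removal of any 2,3-cis isomer
Reagents that add atoms: none
Why: Acid cleaves the methoxymethyl acetal and the freed phenol opens the protonated epoxide at the 4-benzyloxybenzylic carbon in a 6-endo epoxide-opening etherification with inversion, so lower ring C should form 2,3-trans with C3 kept from the epoxide (2R,3R).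

Step 13
Reactants: 18 (2R,3R)-7,8-bis(benzyloxy)-2-[4-(benzyloxy)phenyl]-3-hydroxy-6-iodo-2,3-dihydro-4H-chromen-4-one
Product: 19 (2R,3R)-7,8-bis(benzyloxy)-2-[4-(benzyloxy)phenyl]-6-ethenyl-3-hydroxy-2,3-dihydro-4H-chromen-4-one
Conditions: Bu3SnCH=CH2, Pd(PPh3)4 (5 mol %), toluene, 100 °C
Reagents that add atoms: tributyl(vinyl)stannane, C=C[Sn](CCCC)(CCCC)CCCC
Why: Stille coupling under neutral conditions (oxidative addition of the aryl iodide to zerovalent palladium, transmetalation, reductive elimination) installs the C6 vinyl group without disturbing the α-hydroxy ketone.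

Step 14
Reactants: 19 (2R,3R)-7,8-bis(benzyloxy)-2-[4-(benzyloxy)phenyl]-6-ethenyl-3-hydroxy-2,3-dihydro-4H-chromen-4-one
Product: 20 benzyl (2R,3R)-7,8-bis(benzyloxy)-2-[4-(benzyloxy)phenyl]-6-ethenyl-4-oxo-3,4-dihydro-2H-chromen-3-yl carbonate
Conditions: CbzCl, pyridine, DMAP (cat.), CH2Cl2, 0 °C → rt
Reagents that add atoms: benzyl chloroformate, O=C(Cl)OCc1ccccc1
Why: O-acylation to a benzyl carbonate that masks the 3-hydroxyl through metathesis, epoxidation and Lewis acid treatment and later falls off in the hydrogenolysis, so the base-sensitive dihydroflavonol never needs a basic deacylation.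

Step 15
Reactants: 10 1,2-bis(benzyloxy)-3-{[(1S)-1-[4-(benzyloxy)phenyl]prop-2-en-1-yl]oxy}benzene; 20 benzyl (2R,3R)-7,8-bis(benzyloxy)-2-[4-(benzyloxy)phenyl]-6-ethenyl-4-oxo-3,4-dihydro-2H-chromen-3-yl carbonate
Product: 21 benzyl (2R,3R)-7,8-bis(benzyloxy)-2-[4-(benzyloxy)phenyl]-6-{(1E,3S)-3-[2,3-bis(benzyloxy)phenoxy]-3-[4-(benzyloxy)phenyl]prop-1-en-1-yl}-4-oxo-3,4-dihydro-2H-chromen-3-yl carbonate
Conditions: 10 (2 equiv), Hoveyda–Grubbs second-generation catalyst RuCl2(H2IMes)(=CH-C6H4-2-O-i-Pr) (10 mol %), 1,4-benzoquinone (20 mol %), CH2Cl2, 40 °C; chromatography on Et3N-washed SiO2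
Reagents that add atoms: none
Why: Olefin cross-metathesis between two partners that homodimerise slowly (one branched at the allylic carbon, one ortho-substituted), the conjugated E-alkene being favoured thermodynamically and benzoquinone suppressing ruthenium hydride isomerisation of the allylic ether.

Step 16
Reactants: 21 benzyl (2R,3R)-7,8-bis(benzyloxy)-2-[4-(benzyloxy)phenyl]-6-{(1E,3S)-3-[2,3-bis(benzyloxy)phenoxy]-3-[4-(benzyloxy)phenyl]prop-1-en-1-yl}-4-oxo-3,4-dihydro-2H-chromen-3-yl carbonate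
Product: 22 benzyl (2R,3R)-7,8-bis(benzyloxy)-2-[4-(benzyloxy)phenyl]-6-[(2S,3R)-3-{(R)-[2,3-bis(benzyloxy)phenoxy][4-(benzyloxy)phenyl]methyl}oxiran-2-yl]-4-oxo-3,4-dihydro-2H-chromen-3-yl carbonate (trans-epoxide)
Conditions: 1,2:4,5-di-O-isopropylidene-β-L-erythro-2,3-hexodiulo-2,6-pyranose (L-fructose-derived Shi ketone, 1.0 equiv), KHSO5 (as Oxone, 2KHSO5·KHSO4·K2SO4), NaHCO3 (pH ≈ 8), Bu4NHSO4 (cat.), MeCN/CH2(OMe)2/aq. Na2EDTA, 0 °C; filtered through basic Al2O3 and used directly
Reagents that add atoms: potassium peroxymonosulfate, [K+].[O-]S(=O)(=O)OO; the oxygen is passed on by the dioxirane of the ketone, CC1(C)OC[C@]2(O1)OC[C@@H]3OC(C)(C)O[C@@H]3C24OO4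
Why: Shi asymmetric epoxidation, in which the chiral dioxirane transfers oxygen to the E-alkene stereospecifically through a spiro transition state, so the epoxide is trans and its two new stereocentres (upper C3 and C4) are chosen by the ketone enantiomer and not by C2, while pH ≈ 8 spares the dihydroflavonol carbonate.

Step 17
Reactants: 22 benzyl (2R,3R)-7,8-bis(benzyloxy)-2-[4-(benzyloxy)phenyl]-6-[(2S,3R)-3-{(R)-[2,3-bis(benzyloxy)phenoxy][4-(benzyloxy)phenyl]methyl}oxiran-2-yl]-4-oxo-3,4-dihydro-2H-chromen-3-yl carbonate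
Product: 23 benzyl (2R,3R)-7,8-bis(benzyloxy)-2-[4-(benzyloxy)phenyl]-6-{(2R,3R,4R)-7,8-bis(benzyloxy)-2-[4-(benzyloxy)phenyl]-3-hydroxy-3,4-dihydro-2H-chromen-4-yl}-4-oxo-3,4-dihydro-2H-chromen-3-yl carbonate (upper unit 2,3-cis-3,4-trans)
Conditions: BF3·OEt2 (1.1 equiv), CH2Cl2, −78 → −40 °C; aq. NaHCO3 quench
Reagents that add atoms: none
Why: BF3 binds the epoxide oxygen and lengthens the C4–O bond, whose carbon is benzylic to the lower aryl ring (ortho to its C7 benzyloxy group and para to its ring oxygen); ring A carbon C4a, ortho to the ether oxygen O1 and para to the C7 benzyloxy group, attacks C4 from the side opposite the leaving oxygen, and proton loss rearomatises ring A and frees the C3 hydroxyl on work-up. The closest known reaction is the Lewis-acid-promoted intramolecular Friedel–Crafts epoxy-arene cyclisation of aryl 3-aryl-2,3-epoxypropyl ethers to trans-4-arylchroman-3-ols. The one ring closed is upper ring C (O1–C2–C3–C4–C4a–C8a), formed in the 6-endo mode by attack on the distal epoxide carbon. The one new stereocentre, C4, arises by inversion of the epoxide carbon set in step 16, so the C4 aryl group ends trans to the C3 oxygen while C3 and C2 are carried through unchanged, giving the 2,3-cis-3,4-trans unit. The step needs 6-endo closure by ring A and not 5-exo attack at C3 or attack by ring B: only C4 is benzylically activated, the ortho carbons of ring B are meta to its benzyloxy group and would give a five-membered ring, and C6 of ring A cannot reach. The lower C4 ketone, meta to the reacting benzylic carbon, tempers cation formation so that the opening should stay invertive and not drift to hydride shift, and the low temperature together with the electron-withdrawing epoxide next to C2 disfavours ionisation of the C2 aryl ether.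

Step 18
Reactants: 23 benzyl (2R,3R)-7,8-bis(benzyloxy)-2-[4-(benzyloxy)phenyl]-6-{(2R,3R,4R)-7,8-bis(benzyloxy)-2-[4-(benzyloxy)phenyl]-3-hydroxy-3,4-dihydro-2H-chromen-4-yl}-4-oxo-3,4-dihydro-2H-chromen-3-yl carbonate
Product: 24 (2R,3R)-3,7,8-trihydroxy-2-(4-hydroxyphenyl)-6-[(2R,3R,4S)-3,7,8-trihydroxy-2-(4-hydroxyphenyl)-3,4-dihydro-2H-chromen-4-yl]-2,3-dihydro-4H-chromen-4-one
Conditions: H2 (1 atm), Pd(OH)2/C, THF/MeOH, rt
Reagents that add atoms: none
Why: Catalytic hydrogenolysis removes the six aryl benzyl ethers and the benzyl carbonate (with loss of CO2) under neutral conditions that leave the vinylogous-ester ketone and both heterocycles intact, and it is placed before the reduction because a lower C4 carbinol para to a free phenol would itself be prone to hydrogenolysis.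

Step 19
Reactants: 24 (2R,3R)-3,7,8-trihydroxy-2-(4-hydroxyphenyl)-6-[(2R,3R,4S)-3,7,8-trihydroxy-2-(4-hydroxyphenyl)-3,4-dihydro-2H-chromen-4-yl]-2,3-dihydro-4H-chromen-4-one
Product: 25 (2R,3S,4R)-6-[(2R,3R,4S)-3,7,8-trihydroxy-2-(4-hydroxyphenyl)-3,4-dihydro-2H-chromen-4-yl]-2-(4-hydroxyphenyl)-3,4-dihydro-2H-chromene-3,4,7,8-tetrol (CNP0391561.5)
Conditions: NaBH4 (excess), MeOH, 0 °C, under Ar; AcOH to pH ≈ 5; Sephadex LH-20
Reagents that add atoms: none
Why: Borohydride reduction of the aryl ketone, in which hydride adds axially to C4 of the 2,3-trans dihydroflavonol half-chair so that the new hydroxyl ends equatorial and trans to the C3 hydroxyl (4R), the known course of dihydroflavonol reduction to 2,3-trans-3,4-trans flavan-3,4-diols.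

**Compound list**

1 | 2,3-dihydroxybenzaldehyde | O=Cc1cccc(O)c1O | starting material
2 | 2,3-bis(benzyloxy)benzaldehyde | O=Cc1cccc(OCc2ccccc2)c1OCc1ccccc1 | intermediate
3 | 2,3-bis(benzyloxy)phenyl formate (not isolated) | O=COc1cccc(OCc2ccccc2)c1OCc1ccccc1 | intermediate
4 | 2,3-bis(benzyloxy)phenol | Oc1cccc(OCc2ccccc2)c1OCc1ccccc1 | intermediate
5 | 4-(benzyloxy)benzaldehyde | O=Cc1ccc(OCc2ccccc2)cc1 | starting material
6 | ethyl (2E)-3-[4-(benzyloxy)phenyl]prop-2-enoate | CCOC(=O)/C=C/c1ccc(OCc2ccccc2)cc1 | intermediate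
7 | (2E)-3-[4-(benzyloxy)phenyl]prop-2-en-1-ol | OC/C=C/c1ccc(OCc2ccccc2)cc1 | intermediate
8 | (2E)-3-[4-(benzyloxy)phenyl]prop-2-en-1-yl methyl carbonate | COC(=O)OC/C=C/c1ccc(OCc2ccccc2)cc1 | intermediate
9 | lithium 2,3-bis(benzyloxy)phenoxide (not isolated) | [Li+].[O-]c1cccc(OCc2ccccc2)c1OCc1ccccc1 | intermediate
10 | 1,2-bis(benzyloxy)-3-{[(1S)-1-[4-(benzyloxy)phenyl]prop-2-en-1-yl]oxy}benzene | c5ccccc5COc1ccc([C@@H](Oc3cccc(OCc5ccccc5)c3OCc5ccccc5)C=C)cc1 | intermediate
11 | gallacetophenone, 1-(2,3,4-trihydroxyphenyl)ethanone | CC(=O)c1ccc(O)c(O)c1O | starting material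
12 | 1-[3,4-bis(benzyloxy)-2-hydroxyphenyl]ethanone | CC(=O)c1ccc(OCc2ccccc2)c(OCc2ccccc2)c1O | intermediate
13 | 1-[3,4-bis(benzyloxy)-2-hydroxy-5-iodophenyl]ethanone | CC(=O)c1cc(I)c(OCc2ccccc2)c(OCc2ccccc2)c1O | intermediate
14 | 1-[3,4-bis(benzyloxy)-5-iodo-2-(methoxymethoxy)phenyl]ethanone | CC(=O)c1cc(I)c(OCc2ccccc2)c(OCc2ccccc2)c1OCOC | intermediate
15 | (2E)-1-[3,4-bis(benzyloxy)-5-iodo-2-(methoxymethoxy)phenyl]-3-[4-(benzyloxy)phenyl]prop-2-en-1-one | O=C(/C=C/c1ccc(OCc2ccccc2)cc1)c1cc(I)c(OCc2ccccc2)c(OCc2ccccc2)c1OCOC | intermediate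
16 | [3,4-bis(benzyloxy)-5-iodo-2-(methoxymethoxy)phenyl]{(2R,3S)-3-[4-(benzyloxy)phenyl]oxiran-2-yl}methanone | O=C([C@@H]1O[C@H]1c1ccc(OCc2ccccc2)cc1)c1cc(I)c(OCc2ccccc2)c(OCc2ccccc2)c1OCOC | intermediate
17 | [3,4-bis(benzyloxy)-2-hydroxy-5-iodophenyl]{(2R,3S)-3-[4-(benzyloxy)phenyl]oxiran-2-yl}methanone (not isolated) | O=C([C@@H]1O[C@H]1c1ccc(OCc2ccccc2)cc1)c1cc(I)c(OCc2ccccc2)c(OCc2ccccc2)c1O | intermediate
18 | (2R,3R)-7,8-bis(benzyloxy)-2-[4-(benzyloxy)phenyl]-3-hydroxy-6-iodo-2,3-dihydro-4H-chromen-4-one | Ic1cc2c(c(OCc3ccccc3)c1OCc1ccccc1)O[C@H](c1ccc(OCc3ccccc3)cc1)[C@@H](O)C2=O | intermediate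
19 | (2R,3R)-7,8-bis(benzyloxy)-2-[4-(benzyloxy)phenyl]-6-ethenyl-3-hydroxy-2,3-dihydro-4H-chromen-4-one | C=Cc1cc2c(c(OCc3ccccc3)c1OCc1ccccc1)O[C@H](c1ccc(OCc3ccccc3)cc1)[C@@H](O)C2=O | intermediate
20 | benzyl (2R,3R)-7,8-bis(benzyloxy)-2-[4-(benzyloxy)phenyl]-6-ethenyl-4-oxo-3,4-dihydro-2H-chromen-3-yl carbonate | C=Cc1cc2c(c(OCc3ccccc3)c1OCc1ccccc1)O[C@H](c1ccc(OCc3ccccc3)cc1)[C@@H](OC(=O)OCc1ccccc1)C2=O | intermediate
21 | benzyl (2R,3R)-7,8-bis(benzyloxy)-2-[4-(benzyloxy)phenyl]-6-{(1E,3S)-3-[2,3-bis(benzyloxy)phenoxy]-3-[4-(benzyloxy)phenyl]prop-1-en-1-yl}-4-oxo-3,4-dihydro-2H-chromen-3-yl carbonate | c5ccccc5COc1ccc([C@@H](Oc3cccc(OCc5ccccc5)c3OCc5ccccc5)/C=C/c3cc4c(c(OCc5ccccc5)c3OCc5ccccc5)O[C@H](c3ccc(OCc5ccccc5)cc3)[C@@H](OC(=O)OCc5ccccc5)C4=O)cc1 | intermediate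
22 | benzyl (2R,3R)-7,8-bis(benzyloxy)-2-[4-(benzyloxy)phenyl]-6-[(2S,3R)-3-{(R)-[2,3-bis(benzyloxy)phenoxy][4-(benzyloxy)phenyl]methyl}oxiran-2-yl]-4-oxo-3,4-dihydro-2H-chromen-3-yl carbonate (trans-epoxide, key-step precursor) | c5ccccc5COc1ccc([C@@H](Oc3cccc(OCc5ccccc5)c3OCc5ccccc5)[C@@H]2O[C@H]2c3cc4c(c(OCc5ccccc5)c3OCc5ccccc5)O[C@H](c3ccc(OCc5ccccc5)cc3)[C@@H](OC(=O)OCc5ccccc5)C4=O)cc1 | intermediate
23 | benzyl (2R,3R)-7,8-bis(benzyloxy)-2-[4-(benzyloxy)phenyl]-6-{(2R,3R,4R)-7,8-bis(benzyloxy)-2-[4-(benzyloxy)phenyl]-3-hydroxy-3,4-dihydro-2H-chromen-4-yl}-4-oxo-3,4-dihydro-2H-chromen-3-yl carbonate (key-step product) | c5ccccc5COc1ccc([C@H]2Oc3c(ccc(OCc5ccccc5)c3OCc5ccccc5)[C@H](c3cc4c(c(OCc5ccccc5)c3OCc5ccccc5)O[C@H](c3ccc(OCc5ccccc5)cc3)[C@@H](OC(=O)OCc5ccccc5)C4=O)[C@H]2O)cc1 | intermediate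
24 | (2R,3R)-3,7,8-trihydroxy-2-(4-hydroxyphenyl)-6-[(2R,3R,4S)-3,7,8-trihydroxy-2-(4-hydroxyphenyl)-3,4-dihydro-2H-chromen-4-yl]-2,3-dihydro-4H-chromen-4-one | Oc1ccc([C@H]2Oc3c(ccc(O)c3O)[C@H](c3cc4c(c(O)c3O)O[C@H](c3ccc(O)cc3)[C@@H](O)C4=O)[C@H]2O)cc1 | intermediate
25 | (2R,3S,4R)-6-[(2R,3R,4S)-3,7,8-trihydroxy-2-(4-hydroxyphenyl)-3,4-dihydro-2H-chromen-4-yl]-2-(4-hydroxyphenyl)-3,4-dihydro-2H-chromene-3,4,7,8-tetrol | Oc1ccc([C@H]2Oc3c(ccc(O)c3O)[C@H](c3cc4c(c(O)c3O)O[C@H](c3ccc(O)cc3)[C@@H](O)[C@@H]4O)[C@H]2O)cc1 | target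

**Step count**

Total: 19 steps. Longest linear sequence: 13 steps (11 → 25, steps 7–19).

**Steps most likely to fail**

Step 16 (Shi epoxidation). The ketone enantiomer may be mismatched with the C2 stereocentre and give poor facial selectivity. The dihydroflavonol carbonate may open or hydrolyse during the slow two-phase oxidation, and the electron-rich benzylic epoxide may rearrange on isolation. Fallback, setting out from 21: asymmetric dihydroxylation (OsO4 cat., (DHQ)2PHAL, N-methylmorpholine N-oxide, acetone/H2O, 0 °C) should place both oxygens on the same alkene face and give the syn-diol F1. Trimethyl orthoformate with pyridinium tosylate would convert it into the cyclic orthoformate F2. Acetyl bromide would open F2 through the dioxolanylium ion, bromide entering at the benzylic carbon with inversion, to give the bromo formate F3. KHCO3 in MeOH/THF at 0 °C would then remove the formate and close the epoxide with a second inversion, coming back to the route at 22.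

Step 17 (key cyclisation). The BF3-activated epoxide may undergo hydride shift to a ketone, the C2 benzylic aryl ether may ionise, or the opening may run through a free benzylic cation and lose the C4 configuration. Fallback, setting out from 22: chloroacetyl chloride (Bu4NCl cat., CH2Cl2) would add across the epoxide to give the chloro chloroacetate F4, with chloride anti at C4 and the ester on the C3 oxygen. AgOSO2CF3 with 2,6-di-tert-butylpyridine at −40 °C would ionise the benzylic chloride with participation of the ester carbonyl. The resulting trans-dioxolanylium ion can only be attacked by ring A anti to the C3 oxygen, which enforces the 3,4-trans relation and should give the chloroacetate F5. Thiourea with NaHCO3 in EtOH/THF would then remove the chloroacetyl group, coming back to the route at 23.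

Step 15 (cross-metathesis). The ruthenium carbene may be sequestered as a chelated 2-benzyloxybenzylidene, the styrene may homodimerise, or the allylic ether may isomerise. Fallback, setting out from 10 and 18: cross-metathesis of 10 with pinacol vinylboronate (second-generation Grubbs catalyst, CH2Cl2, 40 °C) would give the (E)-alkenylboronate F6. Iodide 18 would be acylated with CbzCl/pyridine to the iodo carbonate F7. A Suzuki–Miyaura coupling of F6 with F7 (Pd(dppf)Cl2, K3PO4, THF/H2O, rt), in which oxidative addition of the aryl iodide to zerovalent palladium should outpace ionisation of the allylic aryl ether, comes back to the route at 21.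

**Further compounds**

F1 | step 16 | syn-diol of 21 (hydroxyls at upper C3 and C4 on the alkene face used for 22) | c5ccccc5COc1ccc([C@@H](Oc3cccc(OCc5ccccc5)c3OCc5ccccc5)[C@H](O)[C@@H](O)c3cc4c(c(OCc5ccccc5)c3OCc5ccccc5)O[C@H](c3ccc(OCc5ccccc5)cc3)[C@@H](OC(=O)OCc5ccccc5)C4=O)cc1
F2 | step 16 | cyclic orthoformate (2-methoxy-1,3-dioxolane) of F1, mixture at the orthoester carbon | c5ccccc5COc1ccc([C@@H](Oc3cccc(OCc5ccccc5)c3OCc5ccccc5)[C@@H]2OC(OC)O[C@H]2c3cc4c(c(OCc5ccccc5)c3OCc5ccccc5)O[C@H](c3ccc(OCc5ccccc5)cc3)[C@@H](OC(=O)OCc5ccccc5)C4=O)cc1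
F3 | step 16 | bromo formate (bromide at upper C4 with inversion, formate on the C3 oxygen) | c5ccccc5COc1ccc([C@@H](Oc3cccc(OCc5ccccc5)c3OCc5ccccc5)[C@H](OC=O)[C@H](Br)c3cc4c(c(OCc5ccccc5)c3OCc5ccccc5)O[C@H](c3ccc(OCc5ccccc5)cc3)[C@@H](OC(=O)OCc5ccccc5)C4=O)cc1
F4 | step 17 | chloro chloroacetate (chloride at upper C4 with inversion, chloroacetate on the C3 oxygen) | c5ccccc5COc1ccc([C@@H](Oc3cccc(OCc5ccccc5)c3OCc5ccccc5)[C@H](OC(=O)CCl)[C@H](Cl)c3cc4c(c(OCc5ccccc5)c3OCc5ccccc5)O[C@H](c3ccc(OCc5ccccc5)cc3)[C@@H](OC(=O)OCc5ccccc5)C4=O)cc1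
F5 | step 17 | 3-O-chloroacetate of 23 (upper C3) | c5ccccc5COc1ccc([C@H]2Oc3c(ccc(OCc5ccccc5)c3OCc5ccccc5)[C@H](c3cc4c(c(OCc5ccccc5)c3OCc5ccccc5)O[C@H](c3ccc(OCc5ccccc5)cc3)[C@@H](OC(=O)OCc5ccccc5)C4=O)[C@H]2OC(=O)CCl)cc1
F6 | step 15 | 2-{(1E,3S)-3-[2,3-bis(benzyloxy)phenoxy]-3-[4-(benzyloxy)phenyl]prop-1-en-1-yl}-4,4,5,5-tetramethyl-1,3,2-dioxaborolane | c5ccccc5COc1ccc([C@@H](Oc3cccc(OCc5ccccc5)c3OCc5ccccc5)/C=C/B2OC(C)(C)C(C)(C)O2)cc1
F7 | step 15 | benzyl (2R,3R)-7,8-bis(benzyloxy)-2-[4-(benzyloxy)phenyl]-6-iodo-4-oxo-3,4-dihydro-2H-chromen-3-yl carbonate | Ic1cc2c(c(OCc3ccccc3)c1OCc1ccccc1)O[C@H](c1ccc(OCc3ccccc3)cc1)[C@@H](OC(=O)OCc1ccccc1)C2=O
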